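Late in both earlier runs the over-reacted product is still climbing: from 4.00 d to 6.00 d, Tuesday's run goes from 26% to 46% and Sunday's from 7% to 20%. So Ines and Marek agree that the new flask, charged at 0.20 M, stands highest at the end of its window; they dispute how high.

| flask | substrate | gas phase | remark | time |
|---|---|---|---|---|
| Tuesday's | 0.13 M (fed, over 40 h) | 39 mM (held) | run made earlier; the fed solution adds 1.0 times the starting volume |  |
| Sunday's | 0.30 M (fed, over 40 h) | 39 mM (held) | run made earlier; the fed solution adds 1.0 times the starting volume |  |
| flask | 0.20 M (fed, over 40 h) | 39 mM (held) | the fed solution adds 1.0 times the starting volume | 5.0 d |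

| run | time / d | over-reacted product / % | target / % |
|---|---|---|---|
| Tuesday's | 1.25 | 5 | 7 |
| Tuesday's | 1.67 | 9 | 6 |
| Tuesday's | 3.00 | 17 | 6 |
| Tuesday's | 4.00 | 26 | 0 |
| Tuesday's | 6.00 | 46 | 0 |
| Sunday's | 1.25 | 2 | 6 |
| Sunday's | 1.67 | 0 | 3 |
| Sunday's | 3.00 | 5 | 8 |
| Sunday's | 4.00 | 7 | 5 |
| Sunday's | 6.00 | 20 | 1 |

(scatter of a reading: 2 percentage points)

* time up to 5.0 d at which over-reacted product stands highest
* the amount of over-reacted product, in percent of the substrate charged, at that time

- charges are per starting volume, the dose included; the dosed solution carries all of it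
- at the start none of the gas phase is in solution
- percentages count the whole charge, also what has not yet gone in

Ines multiplies each percentage by its charge c. At 6.00 d, Tuesday's run has made 59.8 mM per starting volume and Sunday's 60.0 mM, though Sunday's charge is 2.31 times Tuesday's. She takes the entry of the gas phase into solution as the rate-limiting step, a steady supply indifferent to the charge. Midway between the two late readings, the runs give 46.8 mM and 40.5 mM. Their mean, 43.6 mM, is M, the late make: over-reacted product per starting volume by 5.0 d. Dividing by c gives 21.8% for the flask.

Marek works with F, the fraction of the charge not yet over-reacted. Midway between the same readings, F is 64.0% for Tuesday's run and 86.5% for Sunday's. Placing the flask between them by its charge, on a log scale, gives F = 72.5%, so 27.5% over-reacted.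

I side with Ines: at 6.00 d the runs match in millimolar, while their F stand at 54.0% and 80.0%. The forecast, 22% at 5 d, takes the same side: “The absolute amount formed barely depends on the charge”.

The flask stands highest at 5.00 d, with 23.4%.

    gas phase ⇌ dissolved gas, rate k1*(csat - [dissolved gas]) (kL = 4.63 × 10⁻⁴ min⁻¹)
    substrate + dissolved gas → target (k = 0.849 M⁻¹ min⁻¹)
    dissolved gas + target → over-reacted product (k = 0.772 M⁻¹ min⁻¹)
    2 substrate → homo dimer (k = 8.92 × 10⁻⁴ M⁻¹ min⁻¹)
    target ⇌ isomer of the product (K = 27.8, k = 0.00289 min⁻¹)
    substrate ⇌ dormant form (K = 0.710, k = 8.83 × 10⁻⁵ min⁻¹)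

That is 46.8 mM per starting volume against M of 43.6 mM, and 1.6 percentage points above Ines's figure, where a reading scatters by 2 points. Marek's shares belong much later: at 50.0 d the flask holds 87.6% as over-reacted product and 12.3% as homo dimer, so the charge is the measure there, the make standing above M. With 0.80 M of substrate, M/c gives 5.45% at 5.00 d, but that neighbouring flask stands at 2.01%, which is 16.1 mM, with 54.1% as homo dimer.

The runs were computed with constants of no real substance, and the scatter is random.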